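**Plan**

Retrosynthesis: after removal of the two benzyl ethers, the C2–H and C3–OH bonds are cut back to the C2=C3 bond of a 2-aryl-4H-chromene, which is traced through the flat 1-benzopyrylium (flavylium) salt to a 2-aryl-2H-chromene.
The 2H-chromene is cut at C4–C4a and at O1–C2 into a ring A phenol that already carries the phenethyl chain and a ring B cinnamaldehyde that brings C2, C3 and C4; the phenol is cut at the aryl–CH2 bond of its chain.
Feature that makes the key event possible: the free ring A hydroxyl (later O1) beside an unsubstituted ortho carbon (later C4a) that lies para to the methoxy group; boron ties the aldehyde to this oxygen, the ortho carbon attacks, and the ortho-quinone methide O1=C8a–C4a=C4–C3=C2 so formed closes ring C by oxa-6π electrocyclization.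
Forward order: bibenzyl chain first (B-alkyl Suzuki–Miyaura coupling), then ring C by the annulation, then hydride abstraction at C2 and hydride return at C4; this temporary benzopyrylium oxidation level moves the double bond from C3=C4 to C2=C3.
Stereochemistry: the racemic C2 of the 2H-chromene is erased on purpose; C2 (R) and C3 (S) are then set together by reagent-controlled syn hydroboration of C2=C3 with monoisopinocampheylborane, which can give only the 2,3-trans relation; hydrogenolysis of the benzyl ethers ends the route.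

Key step: step 4

Assumption: the facial sense of monoisopinocampheylborane from (+)-α-pinene is taken over from 1-arylcycloalkenes, because the 2-aryl-4H-chromene shows the reagent the same arrangement of aryl group, ring atoms and vinylic hydrogen; should the opposite face be attacked, the reagent from (−)-α-pinene is used in step 7.

**Route**

Step 1
Reactants: 1 3-(benzyloxy)benzaldehyde
Product: 2 1-(benzyloxy)-3-ethenylbenzene
Conditions: Ph3PCH3Br, KOtBu, THF, 0 °C to rt
Reagents that add atoms: methyltriphenylphosphonium bromide, C[P+](c1ccccc1)(c1ccccc1)c1ccccc1.[Br-]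
Why: Wittig methylenation of an aromatic aldehyde with the non-stabilised ylide, to which the benzyl ether is inert.

Step 2
Reactants: 2 1-(benzyloxy)-3-ethenylbenzene; 3 3-bromo-5-methoxyphenol
Product: 5 3-{2-[3-(benzyloxy)phenyl]ethyl}-5-methoxyphenol, via B-alkyl-9-BBN adduct 4 (not isolated)
Conditions: 9-BBN (1.1 equiv), THF, 0 °C to rt; then 3, PdCl2(dppf) (3 mol %), 3 M aq NaOH, THF, 65 °C
Reagents that add atoms: none
Why: 9-BBN places boron on the terminal carbon of the styrene, and the B-alkyl Suzuki–Miyaura coupling joins this sp3 carbon to the aryl bromide, whose bromine lies meta to both oxygens and so stays reactive even as the phenoxide; the saturated chain is made directly, so no hydrogenation is needed while the benzyl ether is present.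

Step 3
Reactants: 6 4-(benzyloxy)-3-methoxybenzaldehyde
Product: 7 (2E)-3-[4-(benzyloxy)-3-methoxyphenyl]prop-2-enal
Conditions: Ph3P=CHCHO (1.1 equiv), toluene, 90 °C
Reagents that add atoms: (triphenylphosphoranylidene)acetaldehyde, O=CC=P(c1ccccc1)(c1ccccc1)c1ccccc1
Why: Wittig reaction of a stabilised formyl ylide with an aromatic aldehyde should give the E-enal, and the small excess of ylide limits a second homologation.

Step 4
Reactants: 5 3-{2-[3-(benzyloxy)phenyl]ethyl}-5-methoxyphenol; 7 (2E)-3-[4-(benzyloxy)-3-methoxyphenyl]prop-2-enal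
Product: 10 rac-2-[4-(benzyloxy)-3-methoxyphenyl]-5-{2-[3-(benzyloxy)phenyl]ethyl}-7-methoxy-2H-chromene, via benzodioxaborin 8 (not isolated), via ortho-quinone methide 9 (not isolated)
Conditions: PhB(OH)2 (1.2 equiv), EtCO2H (0.3 equiv), toluene, reflux, azeotropic removal of water
Reagents that add atoms: none
Why: Phenol 5 and PhB(OH)2 form a mixed phenylboronate ester that binds aldehyde 7 at boron and delivers its carbonyl carbon to the neighbouring ortho carbon through a six-membered transition state (boron-templated ortho-hydroxyalkylation, C4–C4a bond), giving benzodioxaborin 8, which at reflux expels the PhB=O unit and leaves ortho-quinone methide 9. The closest known reaction type is the phenylboronic acid-mediated condensation of phenols with α,β-unsaturated aldehydes to 2H-chromenes. Ring C then closes by a thermal disrotatory oxa-6π electrocyclization of the 1-oxatriene O1=C8a–C4a=C4–C3=C2 of 9 (O1–C2 bond), which also restores the aromaticity of ring A. The one new stereocenter, C2, forms without control as a racemate and needs none, because step 5 removes it. The step needs C–C bond formation ortho and not para to the hydroxyl group, which the tether through boron to the phenol oxygen secures, and a choice between the two ortho carbons, where the one para to the methoxy group should be favoured over the one squeezed between the two oxygen substituents, as in related templated reactions of 3-alkoxyphenols. The second arene of 5 has no free hydroxyl and cannot enter the template, and the benzyl ethers are stable to the weak acid.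

Step 5
Reactants: 10 rac-2-[4-(benzyloxy)-3-methoxyphenyl]-5-{2-[3-(benzyloxy)phenyl]ethyl}-7-methoxy-2H-chromene
Product: 11 2-[4-(benzyloxy)-3-methoxyphenyl]-5-{2-[3-(benzyloxy)phenyl]ethyl}-7-methoxychromenylium tetrafluoroborate
Conditions: Ph3CBF4 (1.05 equiv), CH2Cl2, 0 °C to rt; precipitation with Et2O
Reagents that add atoms: triphenylcarbenium tetrafluoroborate, F[B-](F)(F)F.c1ccc(cc1)[C+](c1ccccc1)c1ccccc1
Why: Hydride abstraction by the trityl cation from C2, whose C–H bond is benzylic, allylic and next to oxygen, gives the aromatic 10π benzopyrylium ring, so the racemic C2 centre is erased and the salt should precipitate free of neutral by-products.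

Step 6
Reactants: 11 2-[4-(benzyloxy)-3-methoxyphenyl]-5-{2-[3-(benzyloxy)phenyl]ethyl}-7-methoxychromenylium tetrafluoroborate
Product: 12 2-[4-(benzyloxy)-3-methoxyphenyl]-5-{2-[3-(benzyloxy)phenyl]ethyl}-7-methoxy-4H-chromene
Conditions: NaBH4 (excess), MeCN/THF, −20 to 0 °C, inverse addition; aq NaHCO3 work-up
Reagents that add atoms: none
Why: Borohydride reduction of a 2-aryl-1-benzopyrylium salt should deliver hydride to the unsubstituted C4 and not to C2, which is shielded by the aryl group and stabilised by its para-alkoxy donor; inverse addition keeps salt and product apart and the basic work-up protects the acid-labile C2=C3 enol ether.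

Step 7
Reactants: 12 2-[4-(benzyloxy)-3-methoxyphenyl]-5-{2-[3-(benzyloxy)phenyl]ethyl}-7-methoxy-4H-chromene
Product: 14 (2R,3S)-2-[4-(benzyloxy)-3-methoxyphenyl]-5-{2-[3-(benzyloxy)phenyl]ethyl}-7-methoxy-3,4-dihydro-2H-chromen-3-ol, via isopinocampheyl(flavan-3-yl)borane 13 (not isolated)
Conditions: IpcBH2 [from (+)-α-pinene, 1.2 equiv], THF, −25 to 0 °C; then NaOH, H2O2, 0 °C to rt
Reagents that add atoms: hydrogen peroxide, OO
Why: Asymmetric hydroboration of a trisubstituted aryl-substituted cyclic alkene with monoisopinocampheylborane puts boron on C3 (β to O1, away from the aryl group) and hydrogen on C2 from the same face, so the syn addition fixes the 2,3-trans relation, the isopinocampheyl group selects the face that leads to 2R,3S, and oxidation of the C–B bond proceeds with retention.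

Step 8
Reactants: 14 (2R,3S)-2-[4-(benzyloxy)-3-methoxyphenyl]-5-{2-[3-(benzyloxy)phenyl]ethyl}-7-methoxy-3,4-dihydro-2H-chromen-3-ol
Product: 15 Shanciol B [(2R,3S)-2-(4-hydroxy-3-methoxyphenyl)-5-[2-(3-hydroxyphenyl)ethyl]-7-methoxy-3,4-dihydro-2H-chromen-3-ol]
Conditions: H2 (1 atm), Pd/C, EtOAc/MeOH, rt
Reagents that add atoms: none
Why: Hydrogenolysis of the two aryl benzyl ethers over palladium under mild neutral conditions should leave the cyclic benzylic C2–O1 ether, the secondary alcohol and both stereocenters of the flavan-3-ol untouched.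

**Compound list**

1 | 3-(benzyloxy)benzaldehyde | O=Cc1cccc(OCc2ccccc2)c1 | starting material
2 | 1-(benzyloxy)-3-ethenylbenzene | C=Cc1cccc(OCc2ccccc2)c1 | intermediate
3 | 3-bromo-5-methoxyphenol | COc1cc(O)cc(Br)c1 | starting material
4 | 9-{2-[3-(benzyloxy)phenyl]ethyl}-9-borabicyclo[3.3.1]nonane | c1ccc(COc2cccc(CCB3C4CCCC3CCC4)c2)cc1 | intermediate
5 | 3-{2-[3-(benzyloxy)phenyl]ethyl}-5-methoxyphenol | COc1cc(O)cc(CCc2cccc(OCc3ccccc3)c2)c1 | intermediate
6 | 4-(benzyloxy)-3-methoxybenzaldehyde | COc1cc(C=O)ccc1OCc1ccccc1 | starting material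
7 | (2E)-3-[4-(benzyloxy)-3-methoxyphenyl]prop-2-enal | COc1cc(/C=C/C=O)ccc1OCc1ccccc1 | intermediate
8 | rac-4-{(E)-2-[4-(benzyloxy)-3-methoxyphenyl]ethenyl}-5-{2-[3-(benzyloxy)phenyl]ethyl}-7-methoxy-2-phenyl-4H-1,3,2-benzodioxaborinine | COc1cc(CCc2cccc(OCc3ccccc3)c2)c2c(c1)OB(c1ccccc1)OC2/C=C/c1ccc(OCc3ccccc3)c(OC)c1 | intermediate
9 | (6Z)-6-{(2E)-3-[4-(benzyloxy)-3-methoxyphenyl]prop-2-en-1-ylidene}-5-{2-[3-(benzyloxy)phenyl]ethyl}-3-methoxycyclohexa-2,4-dien-1-one | O=C1/C(=C\C=C\c2ccc(OCc3ccccc3)c(OC)c2)C(CCc2cccc(OCc3ccccc3)c2)=CC(OC)=C1 | intermediate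
10 | rac-2-[4-(benzyloxy)-3-methoxyphenyl]-5-{2-[3-(benzyloxy)phenyl]ethyl}-7-methoxy-2H-chromene | COc1cc(CCc2cccc(OCc3ccccc3)c2)c2c(c1)OC(c1ccc(OCc3ccccc3)c(OC)c1)C=C2 | intermediate
11 | 2-[4-(benzyloxy)-3-methoxyphenyl]-5-{2-[3-(benzyloxy)phenyl]ethyl}-7-methoxychromenylium tetrafluoroborate | COc1cc(CCc2cccc(OCc3ccccc3)c2)c2ccc(-c3ccc(OCc4ccccc4)c(OC)c3)[o+]c2c1.F[B-](F)(F)F | intermediate
12 | 2-[4-(benzyloxy)-3-methoxyphenyl]-5-{2-[3-(benzyloxy)phenyl]ethyl}-7-methoxy-4H-chromene | COc1cc(CCc2cccc(OCc3ccccc3)c2)c2c(c1)OC(c1ccc(OCc3ccccc3)c(OC)c1)=CC2 | intermediate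
13 | isopinocampheyl(flavan-3-yl)borane from 12: boron on C3 and the new hydrogen on C2 on the same face, aryl group trans to boron, configuration at C2 and C3 as in 14, isopinocampheyl group from (+)-α-pinene | COc1cc(CCc2cccc(OCc3ccccc3)c2)c2c(c1)O[C@H](c1ccc(OCc3ccccc3)c(OC)c1)[C@@H](B[C@@H]1C[C@@H]3C[C@H]([C@H]1C)C3(C)C)C2 | intermediate
14 | (2R,3S)-2-[4-(benzyloxy)-3-methoxyphenyl]-5-{2-[3-(benzyloxy)phenyl]ethyl}-7-methoxy-3,4-dihydro-2H-chromen-3-ol | COc1cc(CCc2cccc(OCc3ccccc3)c2)c2c(c1)O[C@H](c1ccc(OCc3ccccc3)c(OC)c1)[C@@H](O)C2 | intermediate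
15 | Shanciol B, (2R,3S)-2-(4-hydroxy-3-methoxyphenyl)-5-[2-(3-hydroxyphenyl)ethyl]-7-methoxy-3,4-dihydro-2H-chromen-3-ol | COc1cc(CCc2cccc(O)c2)c2c(c1)O[C@H](c1ccc(O)c(OC)c1)[C@@H](O)C2 | target

**Step count and risks**

Total step count: 8. Longest linear sequence: 7 (steps 1, 2, 4, 5, 6, 7, 8).

Steps most likely to fail:

Step 4. The C–C bond may form in part at the other ortho carbon, the one between hydroxyl and methoxy, and the quinone methide may be trapped by a second phenol before it cyclizes. The fallback fixes the regiochemistry by symmetry and chelation and reaches salt 11 by a condensation. It sets out from 2: hydroboration with 9-BBN gives 4 again, which is coupled (PdCl2(dppf), aq NaOH, THF, 65 °C) with commercial 1-bromo-3,5-dimethoxybenzene to 1-{2-[3-(benzyloxy)phenyl]ethyl}-3,5-dimethoxybenzene F1. Vilsmeier–Haack formylation (POCl3, DMF) should enter next to the chain, where the two open positions are equivalent, and give 2-{2-[3-(benzyloxy)phenyl]ethyl}-4,6-dimethoxybenzaldehyde F2. MgI2·OEt2 should then remove only the methyl group ortho to the formyl group, by chelation, to give 2-{2-[3-(benzyloxy)phenyl]ethyl}-6-hydroxy-4-methoxybenzaldehyde F3. Acid-mediated aldol condensation and cyclodehydration of F3 with commercial 1-[4-(benzyloxy)-3-methoxyphenyl]ethanone (48% aq HBF4, AcOH, rt) should give 11, where the route is rejoined before step 6.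

Step 7. The bulky chiral borane may add slowly to the electron-rich trisubstituted enol ether and with incomplete facial selectivity, and the β-aryloxy organoborane may lose the ring oxygen by elimination if warmed. The fallback separates relative from absolute control. It sets out from 12: hydroboration with BH3·SMe2 (THF, 0 °C) and oxidation (NaOH, H2O2) should give the racemic 2,3-trans alcohol, that is 14 together with the (2S,3R)-enantiomer of 14 F4. Esterification of the mixture with commercial (S)-methoxy(phenyl)acetic acid (DCC, DMAP, CH2Cl2) gives two diastereomers, the (S)-methoxy(phenyl)acetate of 14 F5 and the (S)-methoxy(phenyl)acetate of the enantiomer F6, to be separated by chromatography or crystallisation. Methanolysis of F5 (K2CO3, MeOH) returns 14, where the route is rejoined before step 8.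

Step 6. Hydride may add in part at C2, which only returns 10, and the nucleophilic enol ether product may add to unreduced salt or be hydrolysed on acidic contact. The fallback avoids hydride addition to the cation. It sets out from 11: buffered hydrolysis (NaOAc, MeCN/H2O) should open the pyrylium ring to (2E)-1-[4-(benzyloxy)-3-methoxyphenyl]-3-(2-{2-[3-(benzyloxy)phenyl]ethyl}-6-hydroxy-4-methoxyphenyl)prop-2-en-1-one F7. Hydrogenation of the enone C=C bond with H2 and RhCl(PPh3)3 (benzene/EtOH), which leaves benzyl ethers alone, should give 1-[4-(benzyloxy)-3-methoxyphenyl]-3-(2-{2-[3-(benzyloxy)phenyl]ethyl}-6-hydroxy-4-methoxyphenyl)propan-1-one F8. Cyclodehydration of its ring hemiketal form (PPTS, toluene, reflux, azeotropic removal of water) should give 12, where the route is rejoined before step 7.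

Further compounds
F1 | step 4 | 1-{2-[3-(benzyloxy)phenyl]ethyl}-3,5-dimethoxybenzene | COc1cc(OC)cc(CCc2cccc(OCc3ccccc3)c2)c1
F2 | step 4 | 2-{2-[3-(benzyloxy)phenyl]ethyl}-4,6-dimethoxybenzaldehyde | COc1cc(OC)c(C=O)c(CCc2cccc(OCc3ccccc3)c2)c1
F3 | step 4 | 2-{2-[3-(benzyloxy)phenyl]ethyl}-6-hydroxy-4-methoxybenzaldehyde | COc1cc(O)c(C=O)c(CCc2cccc(OCc3ccccc3)c2)c1
F4 | step 7 | (2S,3R)-2-[4-(benzyloxy)-3-methoxyphenyl]-5-{2-[3-(benzyloxy)phenyl]ethyl}-7-methoxy-3,4-dihydro-2H-chromen-3-ol (enantiomer of 14) | COc1cc(CCc2cccc(OCc3ccccc3)c2)c2c(c1)O[C@@H](c1ccc(OCc3ccccc3)c(OC)c1)[C@H](O)C2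
F5 | step 7 | (2R,3S)-2-[4-(benzyloxy)-3-methoxyphenyl]-5-{2-[3-(benzyloxy)phenyl]ethyl}-7-methoxy-3,4-dihydro-2H-chromen-3-yl (2S)-methoxy(phenyl)acetate | COc1cc(CCc2cccc(OCc3ccccc3)c2)c2c(c1)O[C@H](c1ccc(OCc3ccccc3)c(OC)c1)[C@@H](OC(=O)[C@@H](OC)c1ccccc1)C2
F6 | step 7 | (2S,3R)-2-[4-(benzyloxy)-3-methoxyphenyl]-5-{2-[3-(benzyloxy)phenyl]ethyl}-7-methoxy-3,4-dihydro-2H-chromen-3-yl (2S)-methoxy(phenyl)acetate | COc1cc(CCc2cccc(OCc3ccccc3)c2)c2c(c1)O[C@@H](c1ccc(OCc3ccccc3)c(OC)c1)[C@H](OC(=O)[C@@H](OC)c1ccccc1)C2
F7 | step 6 | (2E)-1-[4-(benzyloxy)-3-methoxyphenyl]-3-(2-{2-[3-(benzyloxy)phenyl]ethyl}-6-hydroxy-4-methoxyphenyl)prop-2-en-1-one | COc1cc(O)c(/C=C/C(=O)c2ccc(OCc3ccccc3)c(OC)c2)c(CCc2cccc(OCc3ccccc3)c2)c1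
F8 | step 6 | 1-[4-(benzyloxy)-3-methoxyphenyl]-3-(2-{2-[3-(benzyloxy)phenyl]ethyl}-6-hydroxy-4-methoxyphenyl)propan-1-one | COc1cc(O)c(CCC(=O)c2ccc(OCc3ccccc3)c(OC)c2)c(CCc2cccc(OCc3ccccc3)c2)c1
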